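Late in the dawn run the target sinks while the starting material goes on falling, and two chemists read that tail differently.

all flasks: starting material 20 mM; free enzyme 0.01 mol%
- dawn: second substrate 2 equiv; temperature 30 °C; the very flask that is asked about, followed so far
- dusk: second substrate 2 equiv; temperature 25 °C; run made earlier
- flask: second substrate 2.00 equiv; temperature 30 °C; time 10 h

- dawn (time / h: target / %, starting material / %): 2.00: 9.9, 87.7; 4.00: 15.1, 76.6; 6.00: 17.5, 67.8; 8.00: 15.4, 59.6; 10.0: 14.2, 51.8
- dusk (time / h: target / %, starting material / %): 2.00: 10.4, 88.1; 4.00: 17.5, 77.0; 6.00: 21.6, 68.4; 8.00: 23.4, 59.8; 10.0: 23.0, 52.2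

(scatter of a reading: 0.5 percentage points)

- theta: at 10 h take out 90% of the target then present, then wait 3.0 h
- delta: change nothing and wait 3.0 h more
- epsilon: at 10 h add free enzyme, 100% of the amount charged, then wait 3.0 h
- zeta: at 10 h add second substrate, 50.0% of the amount charged, then wait 3.0 h
- beta: at 10 h raise the temperature by 10 K, then wait 3.0 h

- removed target is counted in
- the numbers in the tables scatter with a standard deviation of 0.5 percentage points
- additions bring no volume worth counting

- target, in percent of the starting material first charged, at 10 h
- the option that brings most further target ("none" if no option brings more than 2 percentage points) (theta / delta / epsilon / zeta / beta / none)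
- target present, with what was taken out counted in, in percent of the starting material first charged, after delta
- target present, with what was taken out counted in, in percent of the starting material first charged, after beta

Ada holds that the target is a stable end product. The starting material falls with a steady constant k_a = 0.0658 /h, so she counts what 3.0 h more will convert and lands on 23.5% target after delta.

Ben answers that the dawn run's drop of 3.3 percentage points after 6.00 h stands against a scatter of 0.5 points, and that at 10.0 h in that run a share of 34.0% of the charge is neither starting material nor target. He treats both steps as pseudo-first-order. If target is lost at a rate k_d P, where P is the target, then the lost share equals k_d times the area under the target curve. The dawn readings so give k_d = 0.262 /h, the loss constant. The dusk run gives 0.147 /h, which is lower than at the warmer temperature.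

Integrating dP/dt = k_a A − k_d P in closed form, with A the starting material as a fraction of the charge, gives P = R(A − e^(−k_d t)), where R = k_a/(k_d − k_a) = 0.336. Late on, then, the target follows the starting material down.

My own reckoning from this gives 14.9% now and 13.2% after delta. Taking out 90% under theta gains 5.5 points by the same reckoning.

The forecast takes Ben's side with its own numbers: 14.6% (13.8% to 15.4%), 12.9% after delta, 5.5% after beta, and theta as best, since that option “protects the removed 13 points”.

The flask gives 15.1%, and theta is best, bringing 5.2 points. Delta brings −2.5 points and ends at 12.6%, while beta ends at 6.29%. Ben's view stands.

    ternary complex → free enzyme + target (k = 59.0 /min, Ea = 62.0 kJ/mol)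
    free enzyme → unfolded enzyme (k = 1.10 × 10⁻⁴ /min, Ea = 205 kJ/mol)
    second substrate + starting complex ⇌ ternary complex (K = 17.0 /M, k = 2.00 × 10⁵ /M/min, Ea = 32.0 kJ/mol, ΔH = −21.0 kJ/mol)
    starting material + free enzyme ⇌ starting complex (K = 26.0 /M, k = 2.50 × 10⁵ /M/min, Ea = 21.0 kJ/mol, ΔH = −78.0 kJ/mol)
    free enzyme + target → free enzyme + over-reaction product (k = 3300 /M/min, Ea = 44.0 kJ/mol)
    (constants at 30 °C)

By the path from free enzyme plus target to over-reaction product, the target's half-life with free enzyme as charged is 1.8 h; divided by this flask's free share of 68.2% at 10.0 h, that is 2.57 h, beside 2.65 h from k_d. Without that path this flask holds 48.1% target, not 15.1%, a part of the outcome shared with the way back from starting complex. Ada's view fits early: at 1.00 h this flask held 5.77% target and 0.655% over-reaction product. With k_d kept, the neighbour at 1.20 equiv of second substrate, with 67% starting material left, reckons to 10.7%, and it stood at 10.5%.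

(Readings and results stem from a simulated flask for an exercise; noise was put on by code.)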